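The earlier runs and the new flask are calculated for substances that don't exist.

A small charge of incoming ligand, 1.00 M in north-west against 2.0 M of starting complex, made me count ligand first, with delta as my one earlier run.

| flask | starting complex | incoming ligand | remark | time |
|---|---|---|---|---|
| delta | 3 M | 1 M | run made earlier |  |
| north-west | 2.0 M | 1.00 M |  | 30 h |
| west | 2.0 M | 1.50 M |  | 30 h |

delta run (percent of the starting complex charged)

| time / h | side product / % | complex with one exchanged / % | complex with two exchanged / % | starting complex / % |
|---|---|---|---|---|
| 0.500 | 2.3 | 6.5 | 0.5 | 91.2 |
| 0.833 | 6.4 | 6.2 | 0.2 | 85.7 |
| 1.50 | 13.9 | 8.7 | 0.3 | 78.1 |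
| 3.00 | 28.1 | 7.1 | 2.5 | 63.4 |
| 6.00 | 44.6 | 4.0 | 1.7 | 50.1 |

(readings scatter by 0.5 percentage points)

- which of these there is most of at the end, counted by the starting complex in it, north-west (complex with one exchanged / complex with two exchanged / side product / starting complex)
- which of these there is most of at the end, counted by the starting complex in it, west (complex with one exchanged / complex with two exchanged / side product / starting complex)
- the largest of these amounts at the end, in percent of the starting complex charged, north-west
- the largest of these amounts at the end, in percent of the starting complex charged, west

- in percentages every species weighs as the starting complex in it: one side product counts as two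
- no earlier run changes the charge of incoming ligand; that part of a forecast is a guess

1. No reading shows the ligand, so I assumed a cost: one ligand per complex with one exchanged, two per complex with two exchanged, and one per side product, which holds two starting complexes.

2. At delta's last reading, 6.00 h, that made 0.891 M spent of 1 M charged.

3. I called the share of spent ligand standing in side product the ligand yield φ, and read it as 0.751. With charges c_X of ligand and c_M of complex, the ligand reach C = 2φc_X/c_M is the side product, in percent of complex charged, once the ligand is spent with φ held.

4. For north-west I allowed 5.00 times delta's time at 0.667 of its complex, a product above one, so I took the ligand as spent and got C = 75.1%.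

5. For west C came to 113%, over the whole charge, so I turned to the share of spent complex in side product at delta's last reading, 88.7%, and committed west to between 75.1% and 88.7%.

6. A weak link was delta's two-exchanged reading, counted double; moved by 0.5 percentage points either way, it put C for north-west between 72.6% and 77.7%.

The forecast named side product in north-west at 73%, a little under my figure, and side product in west at 73%: “The west forecast assumes ligand order carries over.”

North-west gave side product at 73.2%, and west side product at 76.1%. In north-west incoming ligand was the limiting reagent, with 1.9% of its charge free at 30.0 h, and the side product stood at 0.975 of C.

    starting complex + incoming ligand → leaving ligand + complex with one exchanged (k = 4.70 × 10⁻⁵ L mol⁻¹ s⁻¹)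
    complex with one exchanged + incoming ligand → leaving ligand + complex with two exchanged (k = 4.40 × 10⁻⁵ L mol⁻¹ s⁻¹)
    complex with two exchanged + incoming ligand → leaving ligand + complex with three exchanged (k = 3.70 × 10⁻⁶ L mol⁻¹ s⁻¹)
    starting complex + complex with one exchanged → side product (k = 8.10 × 10⁻⁵ L mol⁻¹ s⁻¹)

In a neighbour flask, west with 0.60 M of incoming ligand, C gives 45.1%. That neighbour flask gave 52.4% of side product with 0.31% of its ligand free, which puts φ there near 0.873.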